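The runs were generated by integration on assumed constants; scatter was added.

| flask | first end groups | second end groups | protic impurity | remark | time |
|---|---|---|---|---|---|
| Wednesday's | 0.030 M | 0.0285 M | 0.015 M | run made earlier |  |
| Friday's | 0.030 M | 0.0285 M | 0.021 M | run made earlier |  |
| Sunday's | 0.030 M | 0.0285 M | 0.033 M | run made earlier |  |
| blue | 0.030 M | 0.0285 M | 0.0150 M | everything together at the start | 6.0 h |
| violet | 0.030 M | 0.0285 M (fed, over 2.5 h) | 0.0150 M | all else is in the flask from the start; the feed brings no volume worth counting | 6.0 h |
| teal | 0.030 M (fed, over 2.5 h) | 0.0285 M | 0.0150 M | all else is in the flask from the start; the feed brings no volume worth counting | 6.0 h |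

| run | time / h | side product / % | links / % | first end groups / % |
|---|---|---|---|---|
| Wednesday's | 0.250 | 3.0 | 24.7 | 71.5 |
| Wednesday's | 0.667 | 14.1 | 32.7 | 53.2 |
| Wednesday's | 1.50 | 29.9 | 30.3 | 40.7 |
| Wednesday's | 4.00 | 54.7 | 18.2 | 27.6 |
| Friday's | 0.250 | 3.6 | 25.2 | 71.6 |
| Friday's | 0.667 | 13.4 | 33.6 | 52.8 |
| Friday's | 1.50 | 29.7 | 29.8 | 40.3 |
| Friday's | 4.00 | 54.6 | 16.7 | 28.8 |
| Sunday's | 0.833 | 16.9 | 32.7 | 49.9 |
| Sunday's | 2.00 | 37.1 | 25.1 | 38.6 |
| Sunday's | 2.50 | 41.9 | 21.6 | 36.9 |
| Sunday's | 4.00 | 54.1 | 14.4 | 30.5 |

(standard deviation of a reading: 0.5 percentage points)

- the flask that comes out highest in amount of side product, in percent of the first end groups charged; "all alike" if 1.5 percentage points covers them all (blue / violet / teal / all alike)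
- amount of side product at the end, in percent of the first end groups charged, blue
- amount of side product at the end, in percent of the first end groups charged, violet
- amount of side product at the end, in percent of the first end groups charged, teal

- percent here means first end groups units held: one side product counts as two
- the earlier runs were read with a standard deviation of 0.5 percentage points
- steps that have been proposed: first end groups + second end groups <-> links; second end groups + protic impurity -> quenched reagent; first end groups + links -> side product

Wednesday's run has blue's charges, so read blue's course from it. Sunday's run, with twice the protic impurity, reads 54.1% of side product at 4.00 h against Wednesday's 54.7%, so set the impurity aside for this reckoning.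

Let O be side product as a fraction of the first end groups charged. One side product counts as two of them. Turn O into odds, y = O/(1−O). Wednesday's run gives y = 0.427 at 1.50 h and 1.21 at 4.00 h; a straight line through these two readings climbs at s = 0.312 h⁻¹ from a start at d = 0.135 h, both read values that carry the scatter. Test the line on a reading it did not use: at 2.50 h it gives 42.6%, and Sunday's run reads 41.9%, with a scatter of 0.5 percentage points.

Fold the recipe in: N = s(t − d − T/2), where T is the feed time, on the assumption that a fed flask runs late by the average wait of a unit under a steady feed, half of T. Blue has no feed, so N = 1.83 and O = 64.7%. For violet and teal, N = 1.44, the odds number of a fed flask, and O = 59.0%. Blue leads by 5.7 points, more than the margin. One number is not enough for the pair, though: N has no term for which end group is fed, so it cannot part violet from teal.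

The forecast gives 65% for blue, 61.5% for violet and 58% for teal, names blue, and holds that “violet's delayed feed holds links low early”. The simulation gives 64.5% for blue, 60.2% for violet and 56.6% for teal, so blue comes out highest.

    first end groups + second end groups ⇌ links (K = 59.9 M⁻¹, k = 1.02 M⁻¹ min⁻¹)
    second end groups + protic impurity → quenched reagent (k = 0.102 M⁻¹ min⁻¹)
    first end groups + links → side product (k = 0.361 M⁻¹ min⁻¹)

The fed value stands 1.2 points below violet and 2.4 points above teal, and teal ends with 58% of its protic impurity against violet's 69%. Now take teal with 0.0071 M of second end groups. The earlier runs share one such charge and show nothing of how N moves with it, so guess that N goes in proportion: N becomes 0.359 and O 26.4%. That flask gives 26.7%, with 70.4% of its first end groups left.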